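The readings were computed for an exercise.

3 answers are wanted, and one quantity serves them.

| flask | J | D | G | temperature | remark | time |
|---|---|---|---|---|---|---|
| beta | 0.43 M | 2 equiv (in portions, 4) | 1.8 equiv | 75 °C | run made earlier; portions every 8.0 min |  |
| zeta | 0.43 M | 2 equiv (in portions, 4) | 4.8 equiv | 86 °C | run made earlier; portions every 8.0 min |  |
| Thursday's | 0.43 M | 2.00 equiv | 3.00 equiv | 80 °C | everything together at the start | 4.0 h |
| Wednesday's | 0.43 M | 2.00 equiv (in portions, 4) | 1.50 equiv | 80 °C | the portions of D follow each other after 8.0 min, the first at the start | 4.0 h |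

| run | time / min | L / % | Q / % |
|---|---|---|---|
| beta | 10.0 | 15.1 | 0 |
| beta | 20.0 | 26.6 | 1.4 |
| beta | 50.0 | 40.0 | 2.4 |
| beta | 120 | 42.1 | 9.0 |
| zeta | 15.0 | 70.5 | 1.4 |
| zeta | 40.0 | 66.0 | 19.3 |
| zeta | 80.0 | 37.9 | 48.3 |
| zeta | 120 | 21.5 | 64.6 |

(each reading ± 1 percentage point)

- which one finishes higher in amount of L, in percent of the J charged ("neither" within 2 percentage points) (Thursday's / Wednesday's / neither)
- amount of L at the end, in percent of the J charged, Thursday's
- amount of L at the end, in percent of the J charged, Wednesday's



A first-order rate constant gives the share of a species lost per minute. In the zeta run L fell from 37.9% to 21.5% between 80.0 min and 120 min. The logarithm of that ratio, divided by the time, gives 0.0142 min⁻¹. In the beta run L stood near 41.1% late on, so read the loss from Q instead. Q gained 6.6 percentage points in 70.0 min. Dividing that gain by the mean L and by the time gives 0.00230 min⁻¹.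

Now I assume the loss is pseudo-first-order, with its constant proportional to the G charged. Divide each constant by its G concentration. Then take the geometric mean, since 80 °C lies near the middle of the two temperatures. This gives the loss constant per unit of G charged, 0.00451 L mol⁻¹ min⁻¹. The even case is the zero of the scale: on this assumption, two flasks at one temperature with equal G keep equal shares of their L.

These flasks are not even. Thursday's carries twice the G of Wednesday's, so I reckon a loss constant of 0.00582 min⁻¹ for Thursday's and 0.00291 min⁻¹ for Wednesday's. I count the loss over the 200 min after 40.0 min. As a starting amount, I take L plus Q at the end of the beta run, 51.1%, for Wednesday's. For Thursday's I take its mean with the zeta run's 86.1%. My reckoning gives 21.4% for Thursday's and 28.5% for Wednesday's, so it puts Wednesday's higher.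

The forecast prints 21% for Thursday's and 33% for Wednesday's, which is above my figure for Wednesday's. It says: “Wednesday ends higher”.

Thursday's gives 11.9% of L and Wednesday's 30.8%, so Wednesday's finishes higher.

    J + Z → X (k = 0.120 L mol⁻¹ min⁻¹, Ea = 63.0 kJ mol⁻¹)
    J + G → L (k = 0.0330 L mol⁻¹ min⁻¹, Ea = 84.0 kJ mol⁻¹)
    L + Z → Q (k = 0.0190 L mol⁻¹ min⁻¹, Ea = 73.0 kJ mol⁻¹)
    G + D → Z (k = 0.0240 L mol⁻¹ min⁻¹, Ea = 74.0 kJ mol⁻¹)
    (constants at 80 °C)

In Thursday's flask L fell from 29.8% at 2.00 h to 11.9% at 4.00 h, on average a constant of 0.00765 min⁻¹ between those times, against the reckoned 0.00582 min⁻¹. Now take the neighbour of Thursday's charged with 1.20 equiv of G. Its loss constant reckons to 0.00233 min⁻¹. Carrying Thursday's 11.9% across the difference in constants over 200 min gives 23.9%. That neighbour flask ended with 27.1% of L and 57.7% of X.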